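(The earlier runs and the new flask were generated by integration on assumed constants; scatter was added.)

Time is the ruler for this flask: at 20 °C I count how many half-times of its lagging change fit into 5.0 d, as one counts time constants on a slow circuit.

| flask | first end groups | second end groups | temperature | remark | time |
|---|---|---|---|---|---|
| gamma | 1 M | 0.95 M | 20 °C | the very flask that is asked about, followed so far |  |
| delta | 1 M | 0.95 M | 26 °C | run made earlier |  |
| flask | 1.0 M | 0.950 M | 20 °C |  | 5.0 d |

| run | time / d | links / % | first end groups / % |
|---|---|---|---|
| gamma | 0.250 | 35 | 72 |
| gamma | 0.833 | 42 | 40 |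
| gamma | 1.25 | 39 | 32 |
| gamma | 2.00 | 42 | 19 |
| gamma | 3.00 | 37 | 14 |
| delta | 0.250 | 33 | 55 |
| delta | 0.833 | 48 | 28 |
| delta | 1.25 | 50 | 23 |
| delta | 2.00 | 51 | 16 |
| delta | 3.00 | 53 | 19 |

(readings scatter by 2 percentage points)

- dusk: change nothing and wait 40 h more
- winter: at 5.0 d take out 90% of the released group then present, then wait 40 h
- dawn: at 5.0 d raise the temperature by 20 K, then wait 40 h

- what is added takes up no volume worth counting

1. links, in percent of the first end groups first charged, at 5.0 d
2. the remedy with the largest gain of links, or "none" below 2 percentage points (dusk / winter / dawn / none)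
3. links present, in percent of the first end groups first charged, after dusk
4. links present, in percent of the first end groups first charged, after dawn

The gamma run is this same flask followed so far, so I read the ladder there. Let A be the first end groups, L the links, both in percent of the charge, and M the rest of the charge, M = charge − A − L.

On the lowest rung, A has fallen to 40% by 0.833 d, and L already reads 42% there, against 37% at 3.00 d, so links stop climbing early.

On the next rung, M reads 18.0% at 0.833 d, 29.0% at 1.25 d and 49.0% at 3.00 d. Taking the last reading as near its plateau, M passes half of it at a half-time of 1.08 d, a reading with the scatter in it.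

On the top rung, 5.0 d holds 4.63 such half-times, so 4.03% of the way remains, and I put dusk below 2 percentage points.

M and L have then reached a fixed split, an equilibrium ratio. From the last two gamma readings, the split ratio M/L is 1.11. The rule is therefore L = (charge − A)/(1 + split). A at 5.0 d I set at its last gamma reading, 14%, as a plain assumption: the gamma readings are still falling, from 19% at 2.00 d to 14% at 3.00 d, so this figure carries the scatter of 2 points and leaves out any further fall. This gives 40.7% for the flask.

The same ratio in the delta run at 26 °C is 0.587, lower than at 20 °C, so I commit to dawn.

The forecast gives 36% now, 36.5% after dusk and 68% after dawn, and chooses dawn, holding that “parking is strongly exothermic”; my 40.7% stands above its first figure.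

The flask gives 40.8% at 5.0 d, 41.1% after dusk and 58.4% after dawn. The gains are 0.28 points for dusk, 1.6 points for winter and 18 points for dawn, so the choice is dawn.

    first end groups + second end groups ⇌ links + released group (K = 34.0, k = 2.28 × 10⁻⁵ L mol⁻¹ s⁻¹, Ea = 64.0 kJ mol⁻¹, ΔH = −72.0 kJ mol⁻¹)
    2 first end groups → homo dimer (k = 8.14 × 10⁻⁹ L mol⁻¹ s⁻¹, Ea = 82.0 kJ mol⁻¹)
    links ⇌ isomer of the product (K = 1.10, k = 1.10 × 10⁻⁵ s⁻¹, Ea = 88.0 kJ mol⁻¹, ΔH = −68.0 kJ mol⁻¹)
    (constants at 20 °C)

M in this flask is the isomer of the product, and the homo dimer changes links by nothing worth counting. Half of the turnover into the isomer is done by 0.993 d, so 5.0 d holds 5.04 such times. With the 15.1% of first end groups that stand in the flask at 5.00 d, the split ratio 1.11 gives 40.2%. The neighbouring flask is charged with 0.60 M of first end groups, other charges and temperature held. There 3.09% remain at 5.00 d, so the same rule gives 45.9% of its charge, and its links stand at 46.5%.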